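Late in a run I want to know where the L stands, so I start there and work back to the first hours. Of L and X, L is the limiting reagent, at 0.10 M against 0.500 M of X, and I keep a ledger of it with three entries: L, J, and Z, which I take as the gap the other two leave.

| flask | L | X | Q | G | remark | time |
|---|---|---|---|---|---|---|
| summer | 0.10 M | 0.50 M | 0.48 mM | 0.12 mM | run made earlier |  |
| ochre | 0.10 M | 0.500 M | 0.24 mM | 0.12 mM |  | 25 h |
| blue | 0.10 M | 0.500 M | 0.24 mM | 0.12 mM |  | 75 h |

summer run (percent of the L charged)

| time / h | J / % | L / % |
|---|---|---|
| 0.417 | 3.5 | 96.0 |
| 0.667 | 4.6 | 94.4 |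
| 1.00 | 7.5 | 91.9 |
| 1.33 | 9.0 | 89.1 |
| 2.00 | 13.1 | 85.0 |
| 3.00 | 18.5 | 78.5 |
| 5.00 | 25.1 | 69.2 |

(each reading ± 0.5 percentage points)

- no earlier run changes the charge of Q; that part of a forecast is a guess

1. which of the two there is more of at the end, ochre (Z / J)
2. which of the two there is more of at the end, blue (Z / J)
3. J at the end, in percent of the L charged, ochre
4. J at the end, in percent of the L charged, blue

The opening of summer gives the first constant: by 2.00 h the reading of L is 85.0%, so I read that it leaves at about 0.0813 /h. Next comes the leak from the pool L + J, which at 5.00 h still holds 94.3%, a leak of 0.0117 /h, slower than the leaving. The third constant is a return. Between 3.00 h and 5.00 h L falls by 0.0465 /h of the charge, less than the leaving constant takes from the L then present. I book the difference as J going back to L, and on the J then present that is 0.0620 /h, a rough reading, since the readings scatter by 0.5 percentage points.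

Now I join the ends. On these summer readings L and J exchange within 6.98 h, shorter than the 25 h of ochre, so late on they should share the pool steadily. J's share of the pool, the leaving constant over the sum of it and the return constant, reads 56.7%, with the scatter of the readings in it. Ochre and blue have the [X] of summer but half the Q, so carrying these constants over unchanged is a guess. With them, my ochre pool is 74.6%, which books J at 42.3% and Z at 25.4%. My blue pool is 41.5%, which books J at 23.5% and Z at 58.5%.

The forecast puts J at 34% in ochre and 28% in blue, with J ahead in ochre and Z in blue, and warns that “The Q effect is a guess”.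

Ochre gives 46.7% of J and blue 33.7%, with Z at 18.2% in ochre and 43.2% in blue. The ochre pool stands at 81.8%, more than my 74.6%. On that pool, J's share gives 46.4% for ochre.

    L + X ⇌ J (K = 3.42 /M, k = 0.00256 /M/min)
    L + X ⇌ Z (K = 95.0 /M, k = 3.14 × 10⁻⁴ /M/min)
    Q + G → D (k = 64.9 /M/min)
    J + Q ⇌ Z + Q, rate k4*[Q]*[J] forward; the back reaction follows from the equilibrium constant (k = 0.996 /M/min)

The flask of ochre read at 4.0 d has Z at 51.1%, so the share gives J 27.7%. The computed J there is 29.0%.

(All runs were computed on assumed constants; noise was put on by code.)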